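**Strategy**

Atom labels: C5 is the spiro atom; C1 (side chain), C2, C3 and C4 (methyl) complete the five-membered ring, and C6, C7=C8, C9 (OH) and C10 the six-membered ring. Because C4 and the quaternary C5 are neighbours and C5 adjoins C1, which can be written as a ketone, the cyclopentane is the imprint of β-methylation and α-allylation of a 2-substituted cyclopentenone. In one operation Me2CuLi methylates (R)-4-silyloxy-2-(2-ethylallyl)cyclopent-2-enone at C4 and allyl iodide traps the enolate at C5, forming C4–CH3 and C5–C6 and setting both centres from one purchased stereocentre. Ozonolysis and aldol condensation later build the cyclohexene ring; the C3 oxygen relays the side chain to C1.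

Key step: step 5

Remarks. Side chain labels: C11 (CH on C1, carrying methyl C12), C13–C15 (CH2), C16 (CH carrying methyl), C17 (CH2O). β is the face of the five-membered ring that carries the C4 methyl group, α the opposite face; in all spiro compounds C6 lies α and C10 β. Assumption: (R)-4-(tert-butyldimethylsilyloxy)cyclopent-2-en-1-one and (R)-3-bromo-2-methylpropan-1-ol are bought as single enantiomers.

**Route**

Step 1
Reactants: 1 2-ethylacrolein
Product: 2 2-methylenebutan-1-ol
Conditions: NaBH4, CeCl3·7H2O, MeOH, 0 °C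
Reagents that add atoms: none
Why: Luche reduction delivers hydride to the aldehyde carbon only (1,2-reduction), so the 1,1-disubstituted alkene is kept.

Step 2
Reactants: 2 2-methylenebutan-1-ol
Product: 5 tributyl(2-methylenebutyl)stannane, via lithium 2-methylenebutan-1-olate 3 (not isolated), via 2-methylenebutyl methanesulfonate 4 (not isolated)
Conditions: n-BuLi, THF, −78 °C; MsCl; then Bu3SnLi (from Bu3SnH, LiN(i-Pr)2), −78 → 0 °C
Reagents that add atoms: tributylstannyllithium, [Li][Sn](CCCC)(CCCC)CCCC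
Why: The allylic mesylate made in the flask is displaced by the stannyl anion (nucleophilic substitution, direct or allylic), and both modes give the same stannane because the allyl unit is symmetric about its central carbon.

Step 3
Reactants: 6 (R)-4-(tert-butyldimethylsilyloxy)cyclopent-2-en-1-one
Product: 7 (R)-4-(tert-butyldimethylsilyloxy)-2-iodocyclopent-2-en-1-one
Conditions: I2, pyridine, CH2Cl2, 0 °C → rt
Reagents that add atoms: iodine, II
Why: α-Iodination of an enone by conjugate addition of pyridine, iodination of the enolate and elimination (Baylis–Hillman-type sequence) leaves the silyloxy-bearing stereocentre untouched.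

Step 4
Reactants: 7 (R)-4-(tert-butyldimethylsilyloxy)-2-iodocyclopent-2-en-1-one; 5 tributyl(2-methylenebutyl)stannane
Product: 8 (R)-4-(tert-butyldimethylsilyloxy)-2-(2-methylenebutyl)cyclopent-2-en-1-one
Conditions: Pd2(dba)3 (cat.), AsPh3, CuI, DMF, rt → 40 °C
Reagents that add atoms: none
Why: Stille coupling of an α-iodoenone with an allylstannane under conditions that speed up transmetalation; the symmetric 2-ethylallyl unit cannot give a regioisomer and the mild temperature should keep the skipped diene out of conjugation.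

Step 5
Reactants: 8 (R)-4-(tert-butyldimethylsilyloxy)-2-(2-methylenebutyl)cyclopent-2-en-1-one; 9 lithium dimethylcuprate; 10 allyl iodide
Product: 12 (2S,3R,4R)-2-allyl-4-(tert-butyldimethylsilyloxy)-3-methyl-2-(2-methylenebutyl)cyclopentan-1-one, via lithium enolate 11 (not isolated)
Conditions: Me2CuLi (from CuI, 2 MeLi), Et2O/THF, −78 °C; then allyl iodide (excess), HMPA, −78 → −40 °C; NH4Cl aq. at −40 °C
Reagents that add atoms: lithium dimethylcuprate 9, C[Cu-]C.[Li+]; allyl iodide 10, C=CCI
Why: The cuprate transfers methyl to the enone β-carbon C4 (copper–enone π-complex, then reductive elimination) and leaves the regiodefined C1=C5 lithium enolate 11, which allyl iodide C-alkylates in an SN2 step accelerated by HMPA; the closest known reaction type is the three-component conjugate addition–enolate alkylation of 4-silyloxycyclopentenones and of 2-alkylcyclopentenones. No ring is closed, so no mode of closure applies. C4 is set by the C3 silyloxy group, which blocks the α face so that methyl enters β (trans); C5 is set by the new C4 methyl, because the electrophile approaches the planar enolate from the α face, anti to the vicinal methyl, making C6 α and leaving the 2-ethylallyl arm (C10) β. The step needs C- over O-allylation, alkylation at the fully substituted C5 with good facial discrimination between two similar arms, and no proton transfer to the C2 enolate, which would expel the silyloxy group; a soft, very reactive iodide in excess, HMPA and a quench at or below −40 °C should secure this, since C5 is the only enolised position until proton exchange sets in.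

Step 6
Reactants: 12 (2S,3R,4R)-2-allyl-4-(tert-butyldimethylsilyloxy)-3-methyl-2-(2-methylenebutyl)cyclopentan-1-one
Product: 14 5α-allyl-3α-(tert-butyldimethylsilyloxy)-4β-methyl-5β-(2-methylenebutyl)cyclopent-1-en-1-yl trifluoromethanesulfonate, via potassium enolate 13 (not isolated)
Conditions: KN(SiMe3)2, THF, −78 °C, 15 min; then N-(5-chloropyridin-2-yl)bis(trifluoromethanesulfonyl)imide (Comins' reagent), −78 °C
Reagents that add atoms: Comins' reagent, O=S(=O)(N(c1ccc(Cl)cn1)S(=O)(=O)C(F)(F)F)C(F)(F)F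
Why: Kinetic enolate O-triflation; C5 is quaternary, so only C2 can be deprotonated, and trapping at −78 °C with a highly reactive triflyl donor should outpace loss of the C3 silyloxy group.

Step 7
Reactants: 14 5α-allyl-3α-(tert-butyldimethylsilyloxy)-4β-methyl-5β-(2-methylenebutyl)cyclopent-1-en-1-yl trifluoromethanesulfonate
Product: 16 3α-(tert-butyldimethylsilyloxy)-4β-methyl-5β-(2-oxobutyl)-5α-(2-oxoethyl)cyclopent-1-en-1-yl trifluoromethanesulfonate, via bis-ozonide 15 (not isolated)
Conditions: O3, CH2Cl2, −78 °C, Sudan Red 7B as end-point indicator; PPh3, −78 °C → rt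
Reagents that add atoms: ozone, [O-][O+]=O
Why: Ozonolysis with reductive work-up cleaves the two electron-rich terminal alkenes to the C7 aldehyde and the C9 ethyl ketone, while the electron-poor enol triflate reacts far more slowly with the electrophilic oxidant.

Step 8
Reactants: 16 3α-(tert-butyldimethylsilyloxy)-4β-methyl-5β-(2-oxobutyl)-5α-(2-oxoethyl)cyclopent-1-en-1-yl trifluoromethanesulfonate
Product: 17 3α-(tert-butyldimethylsilyloxy)-4β,8-dimethyl-9-oxospiro[4.5]deca-1,7-dien-1-yl trifluoromethanesulfonate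
Conditions: Bn2NH·CF3CO2H, benzene, 50 °C
Reagents that add atoms: none
Why: Ammonium-salt-catalysed intramolecular aldol condensation: the ethyl CH2 of the ketone (C8) adds to the aldehyde C7 in the only mode that gives an unstrained (six-membered) ring, and dehydration gives the 2-methylcyclohexenone without creating a stereocentre.

Step 9
Reactants: 17 3α-(tert-butyldimethylsilyloxy)-4β,8-dimethyl-9-oxospiro[4.5]deca-1,7-dien-1-yl trifluoromethanesulfonate
Product: 18 3α-(tert-butyldimethylsilyloxy)-4β,8-dimethylspiro[4.5]deca-1,7-dien-9-one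
Conditions: Pd(OAc)2 (cat.), PPh3, HCO2H, n-Bu3N, DMF, 60 °C
Reagents that add atoms: none
Why: Palladium-catalysed formate reduction of an enol triflate (oxidative addition to zerovalent palladium, decarboxylation of formate to a palladium hydride, reductive elimination) replaces OTf by H and leaves the enone and the allylic silyl ether alone.

Step 10
Reactants: 18 3α-(tert-butyldimethylsilyloxy)-4β,8-dimethylspiro[4.5]deca-1,7-dien-9-one
Product: 19 3α-hydroxy-4β,8-dimethylspiro[4.5]deca-1,7-dien-9-one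
Conditions: HF·pyridine, pyridine, THF, 0 °C → rt
Reagents that add atoms: none
Why: Fluoride-driven cleavage of the only silyl ether frees the C3 hydroxyl group under buffered conditions that the enone and the allylic alcohol tolerate.

Step 11
Reactants: 19 3α-hydroxy-4β,8-dimethylspiro[4.5]deca-1,7-dien-9-one
Product: 22 ethyl 2-(4β,8-dimethyl-9-oxospiro[4.5]deca-2,7-dien-1α-yl)acetate, via mixed orthoester 20 (not isolated), via ketene acetal 21 (not isolated)
Conditions: MeC(OEt)3 (excess), EtCO2H (cat.), xylene, 140 °C, EtOH distilled off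
Reagents that add atoms: triethyl orthoacetate, CC(OCC)(OCC)OCC
Why: Johnson–Claisen rearrangement; the [3,3] shift is suprafacial, so C11 bonds to C1 on the α face that the C3 oxygen leaves, which sets C1 (side chain α, trans to C10 and to the C4 methyl) and moves the alkene to C2=C3.

Step 12
Reactants: 22 ethyl 2-(4β,8-dimethyl-9-oxospiro[4.5]deca-2,7-dien-1α-yl)acetate
Product: 23 ethyl 2-[(9S)-9-hydroxy-4β,8-dimethylspiro[4.5]deca-2,7-dien-1α-yl]acetate
Conditions: (R)-2-methyl-CBS-oxazaborolidine, catecholborane, toluene, −78 °C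
Reagents that add atoms: none
Why: Corey–Bakshi–Shibata reduction; with the C8 alkenyl arm as the large group and the C10 methylene as the small one, the (R)-catalyst should deliver hydride to the face that gives the 9S allylic alcohol (1,2-reduction), and catecholborane at −78 °C leaves the ester and the C2=C3 alkene alone.

Step 13
Reactants: 23 ethyl 2-[(9S)-9-hydroxy-4β,8-dimethylspiro[4.5]deca-2,7-dien-1α-yl]acetate
Product: 24 ethyl 2-[(9S)-9-(tert-butyldimethylsilyloxy)-4β,8-dimethylspiro[4.5]deca-2,7-dien-1α-yl]acetate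
Conditions: TBSCl, imidazole, DMF, rt
Reagents that add atoms: tert-butyldimethylsilyl chloride, CC(C)(C)[Si](C)(C)Cl
Why: Silylation of the secondary allylic alcohol gives an ether that withstands the amide base, the hydride reagents and the mesylation to come.

Step 14
Reactants: 24 ethyl 2-[(9S)-9-(tert-butyldimethylsilyloxy)-4β,8-dimethylspiro[4.5]deca-2,7-dien-1α-yl]acetate
Product: 25 ethyl 2-[(1R,4S,5S,9S)-9-(tert-butyldimethylsilyloxy)-4,8-dimethylspiro[4.5]dec-7-en-1-yl]acetate
Conditions: 2-nitrobenzenesulfonohydrazide, Et3N, CH2Cl2, rt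
Reagents that add atoms: none
Why: Diimide reduction (concerted syn transfer of two hydrogens) is much faster for the cis-disubstituted cyclopentene C2=C3 than for the trisubstituted C7=C8 and creates no stereocentre.

Step 15
Reactants: 26 (R)-3-bromo-2-methylpropan-1-ol
Product: 27 (R)-(3-bromo-2-methylpropoxy)(tert-butyl)dimethylsilane
Conditions: TBSCl, imidazole, CH2Cl2, 0 °C → rt
Reagents that add atoms: tert-butyldimethylsilyl chloride, CC(C)(C)[Si](C)(C)Cl
Why: Standard silylation of a primary alcohol; the stereocentre is not involved.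

Step 16
Reactants: 27 (R)-(3-bromo-2-methylpropoxy)(tert-butyl)dimethylsilane
Product: 29 (S)-5-(tert-butyldimethylsilyloxy)-4-methylpentan-1-ol, via Grignard reagent 28 (not isolated)
Conditions: Mg, THF, rt → 40 °C; then CuI (cat.), ethylene oxide, −30 → 0 °C; NH4Cl aq.
Reagents that add atoms: ethylene oxide, C1CO1
Why: Copper-catalysed ring opening of the epoxide by the primary Grignard reagent adds the two-carbon hydroxyethyl unit, and the stereocentre, one carbon away from magnesium, is not affected.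

Step 17
Reactants: 29 (S)-5-(tert-butyldimethylsilyloxy)-4-methylpentan-1-ol
Product: 30 (S)-tert-butyl[(5-iodo-2-methylpentyl)oxy]dimethylsilane
Conditions: I2, PPh3, imidazole, CH2Cl2, 0 °C → rt
Reagents that add atoms: iodine, II
Why: Appel-type iodination (SN2 on the alkoxyphosphonium salt) of the primary alcohol under buffered conditions that keep the silyl ether.

Step 18
Reactants: 25 ethyl 2-[(1R,4S,5S,9S)-9-(tert-butyldimethylsilyloxy)-4,8-dimethylspiro[4.5]dec-7-en-1-yl]acetate; 30 (S)-tert-butyl[(5-iodo-2-methylpentyl)oxy]dimethylsilane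
Product: 32 ethyl (2R,6S)-7-(tert-butyldimethylsilyloxy)-2-[(1R,4S,5S,9S)-9-(tert-butyldimethylsilyloxy)-4,8-dimethylspiro[4.5]dec-7-en-1-yl]-6-methylheptanoate, via lithium ester enolate 31 (not isolated)
Conditions: LiN(i-Pr)2, THF, −78 °C; then 30, HMPA, −78 → −20 °C
Reagents that add atoms: none
Why: Ester enolate alkylation (SN2); allylic 1,3-strain holds C1–H in the enolate plane, so the iodide reaches C11 from the side of C2, away from the quaternary C5, which should give 11R as in the alkylation of steroidal 17-ylacetate enolates.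

Step 19
Reactants: 32 ethyl (2R,6S)-7-(tert-butyldimethylsilyloxy)-2-[(1R,4S,5S,9S)-9-(tert-butyldimethylsilyloxy)-4,8-dimethylspiro[4.5]dec-7-en-1-yl]-6-methylheptanoate
Product: 33 (2R,6S)-7-(tert-butyldimethylsilyloxy)-2-[(1R,4S,5S,9S)-9-(tert-butyldimethylsilyloxy)-4,8-dimethylspiro[4.5]dec-7-en-1-yl]-6-methylheptan-1-ol
Conditions: LiAlH4, THF, 0 °C
Reagents that add atoms: none
Why: Hydride reduction of the ester to the primary alcohol; the silyl ethers and the trisubstituted alkene are inert and C11 is not epimerised because no base-labile carbonyl remains after reduction.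

Step 20
Reactants: 33 (2R,6S)-7-(tert-butyldimethylsilyloxy)-2-[(1R,4S,5S,9S)-9-(tert-butyldimethylsilyloxy)-4,8-dimethylspiro[4.5]dec-7-en-1-yl]-6-methylheptan-1-ol
Product: 35 tert-butyl{[(2S,6R)-6-[(1R,4S,5S,9S)-9-(tert-butyldimethylsilyloxy)-4,8-dimethylspiro[4.5]dec-7-en-1-yl]-2-methylheptyl]oxy}dimethylsilane, via mesylate 34 (not isolated)
Conditions: MsCl, Et3N, THF, 0 °C; then LiEt3BH (excess), 0 → 50 °C
Reagents that add atoms: none
Why: Mesylation followed by SN2 hydride displacement with LiEt3BH turns CH2OH into the C12 methyl group, a deoxygenation that works on β-branched primary sulfonates.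

Step 21
Reactants: 35 tert-butyl{[(2S,6R)-6-[(1R,4S,5S,9S)-9-(tert-butyldimethylsilyloxy)-4,8-dimethylspiro[4.5]dec-7-en-1-yl]-2-methylheptyl]oxy}dimethylsilane
Product: 36 (2S,6R)-6-[(1R,4S,5S,9S)-9-hydroxy-4,8-dimethylspiro[4.5]dec-7-en-1-yl]-2-methylheptan-1-ol
Conditions: HF·pyridine, pyridine, THF, 0 °C → rt
Reagents that add atoms: none
Why: Fluoride cleaves both silyl ethers in one operation under buffered conditions that should not ionise the allylic alcohol.

Step 22
Reactants: 36 (2S,6R)-6-[(1R,4S,5S,9S)-9-hydroxy-4,8-dimethylspiro[4.5]dec-7-en-1-yl]-2-methylheptan-1-ol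
Product: 37 (2S,6R)-6-[(1R,4S,5S,9S)-9-hydroxy-4,8-dimethylspiro[4.5]dec-7-en-1-yl]-2-methylheptyl acetate
Conditions: AcCl (1.05 equiv), 2,4,6-collidine, CH2Cl2, −78 °C
Reagents that add atoms: acetyl chloride, CC(=O)Cl
Why: Selective O-acylation: the unhindered primary C17 hydroxyl should react far faster with the acyl chloride at low temperature than the secondary allylic C9 hydroxyl flanked by C8 and C10.

**Compound list**

1 | 2-ethylacrolein | CCC(=C)C=O | starting material
2 | 2-methylenebutan-1-ol | CCC(=C)CO | intermediate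
3 | lithium 2-methylenebutan-1-olate | CCC(=C)CO[Li] | intermediate
4 | 2-methylenebutyl methanesulfonate | CCC(=C)COS(C)(=O)=O | intermediate
5 | tributyl(2-methylenebutyl)stannane | CCC(=C)C[Sn](CCCC)(CCCC)CCCC | intermediate
6 | (R)-4-(tert-butyldimethylsilyloxy)cyclopent-2-en-1-one | O=C1C=C[C@H](O[Si](C)(C)C(C)(C)C)C1 | starting material
7 | (R)-4-(tert-butyldimethylsilyloxy)-2-iodocyclopent-2-en-1-one | O=C1C(I)=C[C@H](O[Si](C)(C)C(C)(C)C)C1 | intermediate
8 | (R)-4-(tert-butyldimethylsilyloxy)-2-(2-methylenebutyl)cyclopent-2-en-1-one | CCC(=C)CC1=C[C@H](O[Si](C)(C)C(C)(C)C)CC1=O | intermediate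
9 | lithium dimethylcuprate | C[Cu-]C.[Li+] | starting material (reagent made in the flask from CuI and MeLi)
10 | allyl iodide | C=CCI | starting material
11 | lithium (3R,4R)-4-(tert-butyldimethylsilyloxy)-3-methyl-2-(2-methylenebutyl)cyclopent-1-en-1-olate | [Li]OC1=C(CC(=C)CC)[C@@H](C)[C@H](O[Si](C)(C)C(C)(C)C)C1 | intermediate
12 | (2S,3R,4R)-2-allyl-4-(tert-butyldimethylsilyloxy)-3-methyl-2-(2-methylenebutyl)cyclopentan-1-one | O=C1C[C@@H](O[Si](C)(C)C(C)(C)C)[C@H](C)[C@]1(CC=C)CC(=C)CC | intermediate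
13 | potassium enolate of 12 (C1–OK, C1=C2) | [K]OC1=C[C@@H](O[Si](C)(C)C(C)(C)C)[C@H](C)[C@]1(CC=C)CC(=C)CC | intermediate
14 | 5α-allyl-3α-(tert-butyldimethylsilyloxy)-4β-methyl-5β-(2-methylenebutyl)cyclopent-1-en-1-yl trifluoromethanesulfonate | O=S(=O)(OC1=C[C@@H](O[Si](C)(C)C(C)(C)C)[C@H](C)[C@]1(CC=C)CC(=C)CC)C(F)(F)F | intermediate
15 | bis-ozonide of 14 (both side-chain alkenes as 1,2,4-trioxolanes, epimers at the acetal carbons) | O=S(=O)(OC1=C[C@@H](O[Si](C)(C)C(C)(C)C)[C@H](C)[C@]1(CC2OCOO2)CC2(CC)OCOO2)C(F)(F)F | intermediate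
16 | 3α-(tert-butyldimethylsilyloxy)-4β-methyl-5β-(2-oxobutyl)-5α-(2-oxoethyl)cyclopent-1-en-1-yl trifluoromethanesulfonate | O=S(=O)(OC1=C[C@@H](O[Si](C)(C)C(C)(C)C)[C@H](C)[C@]1(CC=O)CC(=O)CC)C(F)(F)F | intermediate
17 | 3α-(tert-butyldimethylsilyloxy)-4β,8-dimethyl-9-oxospiro[4.5]deca-1,7-dien-1-yl trifluoromethanesulfonate | O=S(=O)(OC1=C[C@@H](O[Si](C)(C)C(C)(C)C)[C@H](C)[C@@]12CC=C(C)C(=O)C2)C(F)(F)F | intermediate
18 | 3α-(tert-butyldimethylsilyloxy)-4β,8-dimethylspiro[4.5]deca-1,7-dien-9-one | C1=C[C@@H](O[Si](C)(C)C(C)(C)C)[C@H](C)[C@@]12CC=C(C)C(=O)C2 | intermediate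
19 | 3α-hydroxy-4β,8-dimethylspiro[4.5]deca-1,7-dien-9-one | C1=C[C@@H](O)[C@H](C)[C@@]12CC=C(C)C(=O)C2 | intermediate
20 | 3α-(1,1-diethoxyethoxy)-4β,8-dimethylspiro[4.5]deca-1,7-dien-9-one | C1=C[C@@H](OC(C)(OCC)OCC)[C@H](C)[C@@]12CC=C(C)C(=O)C2 | intermediate
21 | 3α-(1-ethoxyethenyloxy)-4β,8-dimethylspiro[4.5]deca-1,7-dien-9-one | C1=C[C@@H](OC(=C)OCC)[C@H](C)[C@@]12CC=C(C)C(=O)C2 | intermediate
22 | ethyl 2-(4β,8-dimethyl-9-oxospiro[4.5]deca-2,7-dien-1α-yl)acetate | CCOC(=O)C[C@H]1C=C[C@H](C)[C@@]12CC=C(C)C(=O)C2 | intermediate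
23 | ethyl 2-[(9S)-9-hydroxy-4β,8-dimethylspiro[4.5]deca-2,7-dien-1α-yl]acetate | CCOC(=O)C[C@H]1C=C[C@H](C)[C@@]12CC=C(C)[C@@H](O)C2 | intermediate
24 | ethyl 2-[(9S)-9-(tert-butyldimethylsilyloxy)-4β,8-dimethylspiro[4.5]deca-2,7-dien-1α-yl]acetate | CCOC(=O)C[C@H]1C=C[C@H](C)[C@@]12CC=C(C)[C@@H](O[Si](C)(C)C(C)(C)C)C2 | intermediate
25 | ethyl 2-[(1R,4S,5S,9S)-9-(tert-butyldimethylsilyloxy)-4,8-dimethylspiro[4.5]dec-7-en-1-yl]acetate | CCOC(=O)C[C@H]1CC[C@H](C)[C@@]12CC=C(C)[C@@H](O[Si](C)(C)C(C)(C)C)C2 | intermediate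
26 | (R)-3-bromo-2-methylpropan-1-ol | OC[C@@H](C)CBr | starting material
27 | (R)-(3-bromo-2-methylpropoxy)(tert-butyl)dimethylsilane | CC(C)(C)[Si](C)(C)OC[C@@H](C)CBr | intermediate
28 | [(R)-3-(tert-butyldimethylsilyloxy)-2-methylpropyl]magnesium bromide | CC(C)(C)[Si](C)(C)OC[C@@H](C)C[Mg]Br | intermediate
29 | (S)-5-(tert-butyldimethylsilyloxy)-4-methylpentan-1-ol | CC(C)(C)[Si](C)(C)OC[C@@H](C)CCCO | intermediate
30 | (S)-tert-butyl[(5-iodo-2-methylpentyl)oxy]dimethylsilane | CC(C)(C)[Si](C)(C)OC[C@@H](C)CCCI | intermediate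
31 | lithium enolate of 25 (C11=C(OEt)OLi) | CCOC(O[Li])=C[C@H]1CC[C@H](C)[C@@]12CC=C(C)[C@@H](O[Si](C)(C)C(C)(C)C)C2 | intermediate
32 | ethyl (2R,6S)-7-(tert-butyldimethylsilyloxy)-2-[(1R,4S,5S,9S)-9-(tert-butyldimethylsilyloxy)-4,8-dimethylspiro[4.5]dec-7-en-1-yl]-6-methylheptanoate | CC(C)(C)[Si](C)(C)OC[C@@H](C)CCC[C@@H](C(=O)OCC)[C@H]1CC[C@H](C)[C@@]12CC=C(C)[C@@H](O[Si](C)(C)C(C)(C)C)C2 | intermediate
33 | (2R,6S)-7-(tert-butyldimethylsilyloxy)-2-[(1R,4S,5S,9S)-9-(tert-butyldimethylsilyloxy)-4,8-dimethylspiro[4.5]dec-7-en-1-yl]-6-methylheptan-1-ol | CC(C)(C)[Si](C)(C)OC[C@@H](C)CCC[C@@H](CO)[C@H]1CC[C@H](C)[C@@]12CC=C(C)[C@@H](O[Si](C)(C)C(C)(C)C)C2 | intermediate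
34 | methanesulfonate of 33 | CC(C)(C)[Si](C)(C)OC[C@@H](C)CCC[C@@H](COS(C)(=O)=O)[C@H]1CC[C@H](C)[C@@]12CC=C(C)[C@@H](O[Si](C)(C)C(C)(C)C)C2 | intermediate
35 | tert-butyl{[(2S,6R)-6-[(1R,4S,5S,9S)-9-(tert-butyldimethylsilyloxy)-4,8-dimethylspiro[4.5]dec-7-en-1-yl]-2-methylheptyl]oxy}dimethylsilane | CC(C)(C)[Si](C)(C)OC[C@@H](C)CCC[C@@H](C)[C@H]1CC[C@H](C)[C@@]12CC=C(C)[C@@H](O[Si](C)(C)C(C)(C)C)C2 | intermediate
36 | (2S,6R)-6-[(1R,4S,5S,9S)-9-hydroxy-4,8-dimethylspiro[4.5]dec-7-en-1-yl]-2-methylheptan-1-ol | OC[C@@H](C)CCC[C@@H](C)[C@H]1CC[C@H](C)[C@@]12CC=C(C)[C@@H](O)C2 | intermediate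
37 | (2S,6R)-6-[(1R,4S,5S,9S)-9-hydroxy-4,8-dimethylspiro[4.5]dec-7-en-1-yl]-2-methylheptyl acetate | CC(=O)OC[C@@H](C)CCC[C@@H](C)[C@H]1CC[C@H](C)[C@@]12CC=C(C)[C@@H](O)C2 | target

**Step count and risk**

Total step count: 22. Longest linear sequence: 18 steps (steps 1, 2, 4–14 and 18–22, from 2-ethylacrolein).

The three steps most likely to fail:

Step 5. Proton transfer from the product ketone to unreacted enolate would move the enolate to C2 and expel the silyloxy group; in addition the α face may be discriminated only weakly, because the controlling group is a methyl and the two arms on C5 are alike. The fallback separates the two bond formations. From 8, Me2CuLi in the presence of Me3SiCl (THF, −78 °C, Et3N quench) should give the isolable silyl enol ether {[(3R,4R)-4-(tert-butyldimethylsilyloxy)-3-methyl-2-(2-methylenebutyl)cyclopent-1-en-1-yl]oxy}trimethylsilane F1, in which no basic enolate persists. Palladium-catalysed Tsuji allylation of F1 with diallyl carbonate (Pd2(dba)3, PPh3, catalytic Bu4N[Ph3SiF2], THF, rt) then forms the C5–C6 bond under nearly neutral conditions, anti to the C4 methyl, and the route is rejoined at 12.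

Step 6. The C2 enolate may lose the C3 silyloxy group by E1cB elimination before it is triflated. The fallback never forms that enolate. From 12, ozonolysis (O3, CH2Cl2, −78 °C; PPh3) gives 3α-(tert-butyldimethylsilyloxy)-4β-methyl-5β-(2-oxobutyl)-5α-(2-oxoethyl)cyclopentan-1-one F2. Bn2NH·CF3CO2H in benzene closes the cyclohexenone as in step 8 to give 3α-(tert-butyldimethylsilyloxy)-4β,8-dimethylspiro[4.5]dec-7-ene-1,9-dione F3. NaBH4 in EtOH at −40 °C should reduce the saturated C1 ketone in preference to the conjugated C9 ketone, as with the Wieland–Miescher ketone, to give 1-hydroxy-3α-(tert-butyldimethylsilyloxy)-4β,8-dimethylspiro[4.5]dec-7-en-9-one F4 (either C1 epimer serves). The Burgess reagent (toluene, 60 °C) then removes the C1 hydroxyl with a syn hydrogen of C2, the only neighbour that carries hydrogen, and the route is rejoined at 18.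

Step 12. The facial preference of the substrate (the C4 methyl shields the side of the carbonyl from which hydride must come) may oppose that of the catalyst and erode selectivity at C9. The fallback uses substrate control and then inverts. From 22, Luche reduction (NaBH4, CeCl3·7H2O, MeOH, −78 °C) is expected to deliver hydride from the more open C1 side and give ethyl 2-[(9R)-9-hydroxy-4β,8-dimethylspiro[4.5]deca-2,7-dien-1α-yl]acetate F5. Mitsunobu inversion (4-nitrobenzoic acid, PPh3, DIAD, THF, 0 °C) gives ethyl 2-[(9S)-9-(4-nitrobenzoyloxy)-4β,8-dimethylspiro[4.5]deca-2,7-dien-1α-yl]acetate F6, and K2CO3 in EtOH cleaves the aryl ester while leaving the ethyl ester unchanged, which rejoins the route at 23.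

**Further compounds**

F1 | step 5 | {[(3R,4R)-4-(tert-butyldimethylsilyloxy)-3-methyl-2-(2-methylenebutyl)cyclopent-1-en-1-yl]oxy}trimethylsilane | C[Si](C)(C)OC1=C(CC(=C)CC)[C@@H](C)[C@H](O[Si](C)(C)C(C)(C)C)C1
F2 | step 6 | 3α-(tert-butyldimethylsilyloxy)-4β-methyl-5β-(2-oxobutyl)-5α-(2-oxoethyl)cyclopentan-1-one | O=C1C[C@@H](O[Si](C)(C)C(C)(C)C)[C@H](C)[C@]1(CC=O)CC(=O)CC
F3 | step 6 | 3α-(tert-butyldimethylsilyloxy)-4β,8-dimethylspiro[4.5]dec-7-ene-1,9-dione | O=C1C[C@@H](O[Si](C)(C)C(C)(C)C)[C@H](C)[C@@]12CC=C(C)C(=O)C2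
F4 | step 6 | 1-hydroxy-3α-(tert-butyldimethylsilyloxy)-4β,8-dimethylspiro[4.5]dec-7-en-9-one | OC1C[C@@H](O[Si](C)(C)C(C)(C)C)[C@H](C)[C@@]12CC=C(C)C(=O)C2
F5 | step 12 | ethyl 2-[(9R)-9-hydroxy-4β,8-dimethylspiro[4.5]deca-2,7-dien-1α-yl]acetate | CCOC(=O)C[C@H]1C=C[C@H](C)[C@@]12CC=C(C)[C@H](O)C2
F6 | step 12 | ethyl 2-[(9S)-9-(4-nitrobenzoyloxy)-4β,8-dimethylspiro[4.5]deca-2,7-dien-1α-yl]acetate | CCOC(=O)C[C@H]1C=C[C@H](C)[C@@]12CC=C(C)[C@@H](OC(=O)c3ccc(cc3)[N+](=O)[O-])C2
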